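**Retrosynthetic overview**

1. Target 14 ⇐ C-acetylation at C1 of spiro trione diol 12 ⇐ gem-diprenylation at C3 and hydrolysis of bridged enol ether 10. The C6–O–C10 bridge makes the two sides of the otherwise symmetric phloroglucinol-derived ring different, which fixes the spiro centre.
2. 10 ⇐ anodic dearomative (3+2) spiro-annulation of alkylphloroglucinol 9, forming C5–C11 and O–C10 (cyclohexane ring, C10 stereocentre, latent spiro centre).
3. 9 ⇐ reductive alkylation of phloroglucinol with hydroxy aldehyde 6 (C5–C7).
4. 6 ⇐ (R)-limonene by ozonolysis, aldol ring contraction, epoxidation anti to the isopropenyl group and reductive epoxide opening. C9 is bought; C14 and C8 are controlled by it.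
5. Ring order: cyclopentane (from the limonene ring) → spiro cyclohexane (anodic step, which also dearomatises the arene to the trione ring) → trione substituents last.

Assumption: keto/enol tautomers of the trione ring are treated as one compound and drawn in one convenient form.

Atom labels used below: trione ring C1 (acetyl-bearing), C2 (enol), C3 (diprenyl), C4 (C=O), C5 (spiro), C6 (C=O); carbocycle C7 (CH2 on C5), C8 and C9 (ring-fusion CH), C10 (cyclohexane carbinol), C11 (CH2 on C5), C12, C13 (CH2), C14 (cyclopentane carbinol).

**Route**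

Step 1
Reactants: 1 (R)-(+)-limonene
Product: 3 (3R)-6-oxo-3-(prop-1-en-2-yl)heptanal, via ozonide 2 (not isolated)
Conditions: O3, CH2Cl2, −78 °C, Sudan Red 7B end point; then Me2S, −78 °C → rt
Reagents that add atoms: ozone [O-][O+]=O
Why: Ozone cleaves the trisubstituted ring alkene much faster than the 1,1-disubstituted isopropenyl group, so stopping at the indicator end point gives the keto aldehyde (Criegee ozonolysis, reductive work-up) and leaves the bought C9 stereocentre untouched.

Step 2
Reactants: 3 (3R)-6-oxo-3-(prop-1-en-2-yl)heptanal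
Product: 4 (5S)-2-methyl-5-(prop-1-en-2-yl)cyclopent-1-ene-1-carbaldehyde
Conditions: piperidine (0.2 equiv), AcOH (0.2 equiv), toluene, 80 °C
Reagents that add atoms: none
Why: The enamine of the aldehyde attacks the methyl ketone and the aldol loses water (intramolecular aldol condensation, known for this substrate), making C8=C14 the ring alkene while the non-enolisable C9 keeps its configuration.

Step 3
Reactants: 4 (5S)-2-methyl-5-(prop-1-en-2-yl)cyclopent-1-ene-1-carbaldehyde
Product: 5 (1S,2S,5R)-5-methyl-2-(prop-1-en-2-yl)-6-oxabicyclo[3.1.0]hexane-1-carbaldehyde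
Conditions: 30% aq. H2O2 (3 equiv), NaOH (0.2 equiv), MeOH, 0 °C
Reagents that add atoms: hydrogen peroxide OO
Why: Weitz–Scheffer nucleophilic epoxidation attacks only the enal (the isopropenyl group is no acceptor), and hydroperoxide adds to C14 and closes on C8 from the ring face opposite the neighbouring isopropenyl group (as in the epoxidation of carvone), which sets C14–O trans to it.

Step 4
Reactants: 5 (1S,2S,5R)-5-methyl-2-(prop-1-en-2-yl)-6-oxabicyclo[3.1.0]hexane-1-carbaldehyde
Product: 6 (1S,2R,5R)-2-hydroxy-2-methyl-5-(prop-1-en-2-yl)cyclopentane-1-carbaldehyde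
Conditions: SmI2 (2.2 equiv), THF/MeOH 4:1, −90 °C, 10 min; pH 7 buffer; then Et3N (0.2 equiv), CH2Cl2, rt
Reagents that add atoms: none
Why: Electron transfer to the aldehyde gives a ketyl that cleaves the adjacent C8–O bond, and a second electron and protonation give the aldol (SmI2 reductive opening of an α,β-epoxy carbonyl compound, C14–O retained), after which the Et3N equilibration lets the epimerisable C8 settle with the formyl group trans to both the isopropenyl and the methyl group and hydrogen-bonded to the cis hydroxyl.

Step 5
Reactants: 6 (1S,2R,5R)-2-hydroxy-2-methyl-5-(prop-1-en-2-yl)cyclopentane-1-carbaldehyde; 7 phloroglucinol (3 equiv)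
Product: 9 2-{[(1S,2R,5R)-2-hydroxy-2-methyl-5-(prop-1-en-2-yl)cyclopentyl]methyl}benzene-1,3,5-triol, via quinone methide 8 (not isolated)
Conditions: Hantzsch ester (diethyl 2,6-dimethyl-1,4-dihydropyridine-3,5-dicarboxylate, 1.3 equiv), pyrrolidine (10 mol %), AcOH (10 mol %), EtOH, rt
Reagents that add atoms: none
Why: Condensation of the aldehyde with a ring carbon of phloroglucinol gives quinone methide 8, which the Hantzsch ester reduces by hydride transfer to the exocyclic carbon (three-component reductive alkylation, Knoevenagel condensation/transfer hydrogenation); excess 7 suppresses double alkylation and no stereocentre is touched.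

Step 6
Reactants: 9 2-{[(1S,2R,5R)-2-hydroxy-2-methyl-5-(prop-1-en-2-yl)cyclopentyl]methyl}benzene-1,3,5-triol
Product: 10 bridged spiro enol ether (C5–C11 bond and C6–O–C10 ether bridge formed; trans-hydrindane; free C14–OH)
Conditions: undivided cell, RVC anode, Pt cathode, constant current 4 mA, 2.2 F/mol; (4-BrC6H4)3N (10 mol %), 2,6-lutidine (2 equiv), nBu4NPF6 (0.1 M), HFIP/CH2Cl2 1:4, 5 mM, rt, Ar
Reagents that add atoms: none
Why: Proposed new method: mediated one-electron anodic oxidation gives the phenoxyl radical, whose spin-bearing alkylated ring carbon C5 adds 6-endo to the CH2 end of the isopropenyl group through a chair with the trans-fused cyclopentane equatorial, and the tertiary C10 radical is oxidised to the cation and captured by the one flanking ring oxygen held 1,3-diaxial to it, which sets C10 (O axial, CH3 equatorial) and, because the two flanking C–O carbons were equivalent until capture, makes C5 a single defined stereocentre; the closest known reactions are anodic phenol–alkene (3+2) cycloadditions to dihydrobenzofurans and Mn(OAc)3-type oxidative 6-endo cyclisations of 2-alkyl-1,3-diones, neither shown at the alkyl-bearing carbon of a phloroglucinol.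

Step 7
Reactants: 10 bridged spiro enol ether
Product: 12 spiro trione diol (C3 gem-diprenyl; C6=O, C10–OH and C14–OH free; C1 unsubstituted), via diprenyl enol ether 11 (not isolated)
Conditions: prenyl acetate (2.5 equiv), Pd(PPh3)4 (5 mol %), Et3N (3 equiv), THF, 45 °C; then 1 M aq. HCl, THF, rt
Reagents that add atoms: prenyl acetate CC(C)=CCOC(C)=O; water O
Why: The π-prenyl complex formed from zerovalent palladium alkylates twice at C3, the only carbon between two free carbonyl groups (Tsuji–Trost allylation at the unsubstituted allyl terminus; the C1–H of the bridged vinylogous ester is not nucleophilic), and aqueous acid then hydrolyses the vinylogous ester at C6 without breaking the bridgehead C10–O bond, so C10 keeps its configuration and the spiro centre is now fixed by the unsymmetrical substitution.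

Step 8
Reactants: 12 spiro trione diol
Product: 14 CNP0266834.3 (target), via enol acetate 13 (not isolated)
Conditions: Ac2O (1.1 equiv), Et3N (2 equiv), DMAP (0.3 equiv), CH2Cl2, 0 °C → rt
Reagents that add atoms: acetic anhydride CC(=O)OC(C)=O
Why: O-acetylation of the enol followed by DMAP-mediated O-to-C acyl migration (rearrangement of an enol ester to a 2-acyl-1,3-dione) places the acetyl group on C1, the only enolisable carbon left, while the two tertiary alcohols do not react with one equivalent of Ac2O at this temperature.

**Compound list**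

1 | (R)-(+)-limonene, (4R)-1-methyl-4-(prop-1-en-2-yl)cyclohex-1-ene | CC1=CC[C@@H](CC1)C(C)=C | starting material
2 | ozonide of the ring alkene of 1 (1,2,4-trioxolane bridging the former alkene carbons; mixture at these two carbons; isopropenyl carbon R as in 1) | CC12CC[C@@H](C(C)=C)CC(O1)OO2 | intermediate
3 | (3R)-6-oxo-3-(prop-1-en-2-yl)heptanal | O=CC[C@@H](CCC(C)=O)C(C)=C | intermediate
4 | (5S)-2-methyl-5-(prop-1-en-2-yl)cyclopent-1-ene-1-carbaldehyde | O=CC1=C(C)CC[C@H]1C(C)=C | intermediate
5 | (1S,2S,5R)-5-methyl-2-(prop-1-en-2-yl)-6-oxabicyclo[3.1.0]hexane-1-carbaldehyde (epoxide trans to isopropenyl) | O=C[C@@]12O[C@]1(C)CC[C@H]2C(C)=C | intermediate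
6 | (1S,2R,5R)-2-hydroxy-2-methyl-5-(prop-1-en-2-yl)cyclopentane-1-carbaldehyde (CHO cis to OH, trans to CH3 and to isopropenyl) | O=C[C@@H]1[C@](C)(O)CC[C@H]1C(C)=C | intermediate
7 | phloroglucinol, benzene-1,3,5-triol | Oc1cc(O)cc(O)c1 | starting material
8 | quinone methide, 3,5-dihydroxy-6-{[(1S,2R,5R)-2-hydroxy-2-methyl-5-(prop-1-en-2-yl)cyclopentyl]methylidene}cyclohexa-2,4-dien-1-one (alkene geometry not defined) | O=C1C=C(O)C=C(O)C1=C[C@@H]2[C@](C)(O)CC[C@H]2C(C)=C | intermediate
9 | 2-{[(1S,2R,5R)-2-hydroxy-2-methyl-5-(prop-1-en-2-yl)cyclopentyl]methyl}benzene-1,3,5-triol | Oc1cc(O)c(C[C@@H]2[C@](C)(O)CC[C@H]2C(C)=C)c(O)c1 | intermediate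
10 | bridged spiro enol ether: 5-hydroxycyclohexa-2,5-dienone ring spiro-fused at C5 to the trans-hydrindane; C6 enol oxygen bonded to C10 (five-membered ether ring C5–C6–O–C10–C11); C10–O axial, C10–CH3 equatorial; C14–OH free and cis to C7; C8, C9, C10, C14 and C5 configured as in 14 | O=C1C=C(O)[C@@]2(C[C@H]3[C@@H](CC[C@@]3(C)O)[C@]4(C)C2)C(O4)=C1 | intermediate
11 | diprenyl enol ether: 10 with two 3-methylbut-2-enyl groups on C3 and C4 as ketone | O=C1C(CC=C(C)C)(CC=C(C)C)C(=O)[C@@]2(C[C@H]3[C@@H](CC[C@@]3(C)O)[C@]4(C)C2)C(O4)=C1 | intermediate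
12 | spiro trione diol: 14 without the acetyl group (C1–H; C2 enol, C4 and C6 carbonyl; C3 gem-diprenyl; C10–OH and C14–OH) | OC1=CC(=O)[C@]2(C[C@H]3[C@@H](CC[C@@]3(C)O)[C@@](C)(O)C2)C(=O)C1(CC=C(C)C)CC=C(C)C | intermediate
13 | enol acetate of 12 (drawn on the C2 oxygen; the C6 regioisomer reacts the same way) | CC(=O)OC1=CC(=O)[C@]2(C[C@H]3[C@@H](CC[C@@]3(C)O)[C@@](C)(O)C2)C(=O)C1(CC=C(C)C)CC=C(C)C | intermediate
14 | CNP0266834.3: 2-acetyl-3-hydroxy-4,4-bis(3-methylbut-2-enyl)cyclohex-2-ene-1,5-dione spiro-fused at C5 (S) to the trans-hydrindane-diol; C8 S, C9 R, C10 S, C14 R | CC(=O)C1=C(O)C(CC=C(C)C)(CC=C(C)C)C(=O)[C@@]2(C[C@H]3[C@@H](CC[C@@]3(C)O)[C@@](C)(O)C2)C1=O | target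

**Step count**

Total steps: 8. Longest linear sequence: 8 (1 → 14); phloroglucinol 7 enters at step 5.

**Three steps most likely to fail**

Step 6 (the new anodic annulation). Risks are coupling of two phenoxyl radicals at the free ring positions, over-oxidation to the phenoxonium ion (capture at C5 by the C14 hydroxyl, or loss of a C7 proton to a quinone methide), and slow addition of the stabilised radical to the unactivated alkene. The fallback uses known reactions only, sets out from 9 and comes back at 10. The three phenols of 9 are acetylated (Ac2O, pyridine, 0 °C; the tertiary alcohol stays free) to triacetate F1. mCPBA (NaHCO3, CH2Cl2, 0 °C) epoxidises the isopropenyl group to epoxide F2 as both C10 epimers. K2CO3 in MeOH removes the acetates, and the phloroglucinolate opens the epoxide at its CH2 carbon through the alkylated ring carbon (alkylative dearomatisation, six-membered ring) to spiro trione diol F3. PPTS in toluene at 80 °C with removal of water closes the enol ether only from the C10 epimer whose hydroxyl is 1,3-diaxial to a ring carbonyl and gives 10; the other epimer is removed by chromatography. The price is that C10 is no longer controlled.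

Step 5 (reductive alkylation). Risks are amine-induced dehydration of the β-hydroxy aldehyde back to enal 4 (which would then give a chromene with 7), double alkylation, and slow condensation of the branched aldehyde. The fallback sets out from 6 and 7 and comes back at 9. Aldehyde 6, 7 (3 equiv) and 1H-benzotriazole are condensed without amine (EtOH, catalytic AcOH, rt) to benzotriazole adduct F4, an isolable quinone methide precursor (benzotriazole-assisted ortho-alkylation of phenols). NaBH4 in THF at 50 °C then eliminates benzotriazole and reduces the quinone methide to 9.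

Step 7 (double prenylation and hydrolysis). Risks are an incomplete second prenylation at the crowded C3, branched (1,1-dimethylallyl) or O-prenyl isomers, and acid-induced cyclisation of an enol oxygen onto a prenyl group during hydrolysis. The fallback sets out from 10 and comes back at 11. Allyl acetate, Pd(PPh3)4 and Et3N in THF give diallyl enol ether F5; the smaller electrophile makes the second alkylation easy and has no regiochemistry. Cross-metathesis with 2-methyl-2-butene (as solvent) using (H2IMes)(PCy3)Cl2Ru=CHPh (second-generation Grubbs catalyst, 5 mol %, 40 °C) converts both allyl groups into prenyl groups and gives 11, now isolated. 11 is hydrolysed with oxalic acid in wet THF to 12.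

**Further compounds**

F1 | step 6 | 2-{[(1S,2R,5R)-2-hydroxy-2-methyl-5-(prop-1-en-2-yl)cyclopentyl]methyl}benzene-1,3,5-triyl triacetate | CC(=O)Oc1cc(OC(C)=O)c(C[C@@H]2[C@](C)(O)CC[C@H]2C(C)=C)c(OC(C)=O)c1
F2 | step 6 | epoxide of F1 at the isopropenyl group (2-methyloxiran-2-yl; both epimers at the new oxirane carbon) | CC(=O)Oc1cc(OC(C)=O)c(C[C@@H]2[C@](C)(O)CC[C@H]2C3(C)CO3)c(OC(C)=O)c1
F3 | step 6 | spiro trione diol without bridge: 3,5-dihydroxycyclohexa-2,5-dienone ring spiro-fused at C5 to the trans-hydrindane with C10–OH (both C10 epimers) and C14–OH | O=C1C=C(O)C2(C[C@H]3[C@@H](CC[C@@]3(C)O)C(C)(O)C2)C(O)=C1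
F4 | step 5 | 2-{(1H-benzotriazol-1-yl)[(1R,2R,5R)-2-hydroxy-2-methyl-5-(prop-1-en-2-yl)cyclopentyl]methyl}benzene-1,3,5-triol (both epimers at the new CH) | Oc1cc(O)c(C(n2nnc3ccccc23)[C@@H]4[C@](C)(O)CC[C@H]4C(C)=C)c(O)c1
F5 | step 7 | diallyl enol ether: 11 with two prop-2-enyl groups on C3 in place of the prenyl groups | O=C1C(CC=C)(CC=C)C(=O)[C@@]2(C[C@H]3[C@@H](CC[C@@]3(C)O)[C@]4(C)C2)C(O4)=C1
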